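**Plan**
- Retrosynthesis (flavanone numbering): the three O–Si bonds are cut first, then the C2–C3 bond of ring C, then the diazo group at C3 (back to an acetyl group), then the O1–CH2 ether bond, and last the C6–geranyl bond.
- Enabling feature: C2 is a methine that is benzylic to ring B and bound to O1. It therefore maps onto an O1–CH2–aryl ether whose C–H bond can accept a carbenoid sitting at C3 next to the C4 carbonyl on ring A.
- Forward: ring A is bought as 2,4,6-trihydroxyacetophenone (C4 and C3 already in place) and C-geranylated. Its three hydroxyls are then differentiated: O7 silyl, O1 isovanillyl ether by Mitsunobu reaction, O5 silyl. Ring B comes from isovanillin.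
- The methyl ketone is turned into the diazoketone by diazo transfer, so no aryllithium, acid chloride or diazomethane is used next to the silyl ethers and the geranyl chain.
- Ring C is the only ring made (step 8). C2, the only stereocentre, is set there by a chiral dirhodium carboxylate; the E alkene is carried unchanged from geranyl bromide.
- Buffered fluoride then frees the three phenols.

Key step: step 8

Remarks: TBS = tert-butyldimethylsilyl; geranyl = (2E)-3,7-dimethylocta-2,6-dien-1-yl. Open-chain intermediates use acetophenone numbering, ring C compounds use flavanone numbering.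
The route is written for the enantiomer of Rh2(PTTL)4 that delivers the 2S product.

**Step 1**
Reactants: 1 2,4,6-trihydroxyacetophenone; 2 geranyl bromide
Product: 3 3-geranyl-2,4,6-trihydroxyacetophenone
Conditions: K2CO3, acetone, reflux
Reagents that add atoms: none
Why: Base-mediated C-alkylation of an acylphloroglucinol phenoxide (the ring carbon between two hydroxyls is the soft nucleophilic site) by SN2 attack on the primary allylic bromide; the two free ring positions of 1 are equivalent, so only one C-monogeranyl isomer is possible, and the E alkene of 2 is not touched.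

**Step 2**
Reactants: 3 3-geranyl-2,4,6-trihydroxyacetophenone
Product: 4 1-[4-(tert-butyldimethylsilyloxy)-3-geranyl-2,6-dihydroxyphenyl]ethanone
Conditions: TBSCl (1 equiv), imidazole, DMF, 0 °C
Reagents that add atoms: tert-butyldimethylsilyl chloride, CC(C)(C)[Si](C)(C)Cl
Why: Imidazole-promoted silylation should pick the 4-hydroxyl, which is para to the acetyl group, the most acidic of the three and unable to hydrogen-bond to the carbonyl, while one equivalent of silyl chloride at 0 °C limits reaction at the ortho hydroxyls.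

**Step 3**
Reactants: 5 isovanillin (3-hydroxy-4-methoxybenzaldehyde)
Product: 6 3-(tert-butyldimethylsilyloxy)-4-methoxybenzaldehyde
Conditions: TBSCl, imidazole, CH2Cl2, rt
Reagents that add atoms: tert-butyldimethylsilyl chloride, CC(C)(C)[Si](C)(C)Cl
Why: Routine imidazole-promoted silylation of a phenol; the aldehyde is inert.

**Step 4**
Reactants: 6 3-(tert-butyldimethylsilyloxy)-4-methoxybenzaldehyde
Product: 7 [3-(tert-butyldimethylsilyloxy)-4-methoxyphenyl]methanol
Conditions: NaBH4, MeOH, 0 °C
Reagents that add atoms: none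
Why: Borohydride reduction of an aromatic aldehyde to the benzylic alcohol, under which an unactivated aryl silyl ether is stable at 0 °C.

**Step 5**
Reactants: 4 1-[4-(tert-butyldimethylsilyloxy)-3-geranyl-2,6-dihydroxyphenyl]ethanone; 7 [3-(tert-butyldimethylsilyloxy)-4-methoxyphenyl]methanol
Product: 8 1-[6-{[3-(tert-butyldimethylsilyloxy)-4-methoxybenzyl]oxy}-4-(tert-butyldimethylsilyloxy)-3-geranyl-2-hydroxyphenyl]ethanone
Conditions: PPh3, DIAD, THF, 0 °C → rt
Reagents that add atoms: none
Why: Mitsunobu etherification under neutral conditions (which spare the acyl-activated 4-O-silyl ether) should take place at the 6-hydroxyl, which has a ring hydrogen as neighbour, in preference to the 2-hydroxyl, which is shielded by the geranyl chain and pushed into the stronger hydrogen bond to the carbonyl; once one ortho oxygen is etherified the other is fully chelated and does not react further.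

**Step 6**
Reactants: 8 1-[6-{[3-(tert-butyldimethylsilyloxy)-4-methoxybenzyl]oxy}-4-(tert-butyldimethylsilyloxy)-3-geranyl-2-hydroxyphenyl]ethanone
Product: 9 1-[2-{[3-(tert-butyldimethylsilyloxy)-4-methoxybenzyl]oxy}-4,6-bis(tert-butyldimethylsilyloxy)-5-geranylphenyl]ethanone
Conditions: TBSOTf (1.2 equiv), 2,6-lutidine, CH2Cl2, −78 → 0 °C
Reagents that add atoms: tert-butyldimethylsilyl trifluoromethanesulfonate, CC(C)(C)[Si](C)(C)OS(=O)(=O)C(F)(F)F
Why: A silyl triflate with a hindered pyridine base is the standard means of silylating a chelated, flanked phenol, and low temperature with only a slight excess of reagent keeps the methyl ketone from being converted into its silyl enol ether.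

**Step 7**
Reactants: 9 1-[2-{[3-(tert-butyldimethylsilyloxy)-4-methoxybenzyl]oxy}-4,6-bis(tert-butyldimethylsilyloxy)-5-geranylphenyl]ethanone
Product: 11 2-diazo-1-[2-{[3-(tert-butyldimethylsilyloxy)-4-methoxybenzyl]oxy}-4,6-bis(tert-butyldimethylsilyloxy)-5-geranylphenyl]ethanone, via the trifluoroacetyl diketone 10 (not isolated)
Conditions: LiN(SiMe3)2, THF, −78 °C; CF3CO2CH2CF3, −78 °C; cold 5% aq. HCl work-up; then 4-acetamidobenzenesulfonyl azide, Et3N, H2O (1 equiv), MeCN, rt
Reagents that add atoms: 4-acetamidobenzenesulfonyl azide, CC(=O)Nc1ccc(cc1)S(=O)(=O)N=[N+]=[N-]; 2,2,2-trifluoroethyl trifluoroacetate, FC(F)(F)COC(=O)C(F)(F)F (its atoms stay only in 10)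
Why: Detrifluoroacetylative diazo transfer (Danheiser variant of the Regitz reaction): the kinetic lithium enolate of the methyl ketone is C-acylated by the trifluoroacetate ester, and the resulting 1,3-diketone takes the diazo group from the sulfonyl azide while the trifluoroacetyl group leaves on the sulfonamide nitrogen, so that no acid chloride, HCl gas or diazomethane meets the silyl ethers and the geranyl chain.

**Step 8**
Reactants: 11 2-diazo-1-[2-{[3-(tert-butyldimethylsilyloxy)-4-methoxybenzyl]oxy}-4,6-bis(tert-butyldimethylsilyloxy)-5-geranylphenyl]ethanone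
Product: 12 (2S)-5,7-bis(tert-butyldimethylsilyloxy)-2-[3-(tert-butyldimethylsilyloxy)-4-methoxyphenyl]-6-geranylchroman-4-one
Conditions: Rh2(PTTL)4 (dirhodium tetrakis[N-phthaloyl-tert-leucinate], 1 mol%) of the chiral sense that gives (2S)-12, toluene, −20 → 0 °C, slow addition of 11
Reagents that add atoms: none
Why: Loss of N2 from 11 at the dirhodium core should give an electrophilic acyl carbenoid at C3, which inserts into a benzylic C–H bond of the O1–CH2–aryl group through a concerted, asynchronous three-centre transition state with hydride-like transfer, forming the C2–C3 bond. The closest known reaction type is the intramolecular C–H insertion of 2-alkoxyaryl diazoketones to chroman-4-ones under divalent rhodium carboxylate catalysis, applied here to a benzyl ether. The new bond makes ring C by a 1,6-closure (carbenoid carbon, C4, C4a, C8a, O1, benzylic carbon); no five-membered alternative exists because the fifth atom is the ether oxygen, which has no hydrogen. C2 is the only new stereocentre and is set by the catalyst alone: the substrate is achiral, the two benzylic hydrogens are enantiotopic, and the phthalimido walls of the tert-leucinate ligands decide which of them faces the carbenoid. The step needs insertion to win over attack of the carbenoid on O1 (oxonium ylide, then [1,2]-benzyl shift to a benzofuranone), on the silylated O5 and on the geranyl alkenes. The substrate favours insertion because the 4-methoxy-3-silyloxyphenyl group makes the benzylic C–H hydridic, O1 is a weak donor as part of a vinylogous ester, the two ortho substituents twist the acyl group out of the ring plane towards the CH2 group, the bulky silyl ethers shield O5 and offer no activated C–H bond, and the nearer geranyl alkene could only be reached through a strained meta-bridged ring.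

**Step 9**
Reactants: 12 (2S)-5,7-bis(tert-butyldimethylsilyloxy)-2-[3-(tert-butyldimethylsilyloxy)-4-methoxyphenyl]-6-geranylchroman-4-one
Product: 13 (2S)-6-geranyl-5,7-dihydroxy-2-(3-hydroxy-4-methoxyphenyl)chroman-4-one (CNP0264411.1)
Conditions: Bu4NF, AcOH (1:1), THF, 0 °C
Reagents that add atoms: none
Why: Fluoride cleaves the three aryl O–Si bonds, and the acetic acid buffer keeps the liberated 5- and 7-phenols protonated, which should prevent retro-oxa-Michael opening of ring C and thus loss of configuration at C2; the geranyl alkenes are inert.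

**Compound list**
1 | 2,4,6-trihydroxyacetophenone | CC(=O)c1c(O)cc(O)cc1O | starting material
2 | geranyl bromide, (2E)-1-bromo-3,7-dimethylocta-2,6-diene | CC(C)=CCC/C(C)=C/CBr | starting material
3 | 3-geranyl-2,4,6-trihydroxyacetophenone | CC(=O)c1c(O)cc(O)c(C/C=C(\C)CCC=C(C)C)c1O | intermediate
4 | 1-[4-(tert-butyldimethylsilyloxy)-3-geranyl-2,6-dihydroxyphenyl]ethanone | CC(=O)c1c(O)cc(O[Si](C)(C)C(C)(C)C)c(C/C=C(\C)CCC=C(C)C)c1O | intermediate
5 | isovanillin, 3-hydroxy-4-methoxybenzaldehyde | COc1ccc(C=O)cc1O | starting material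
6 | 3-(tert-butyldimethylsilyloxy)-4-methoxybenzaldehyde | COc1ccc(C=O)cc1O[Si](C)(C)C(C)(C)C | intermediate
7 | [3-(tert-butyldimethylsilyloxy)-4-methoxyphenyl]methanol | COc1ccc(CO)cc1O[Si](C)(C)C(C)(C)C | intermediate
8 | 1-[6-{[3-(tert-butyldimethylsilyloxy)-4-methoxybenzyl]oxy}-4-(tert-butyldimethylsilyloxy)-3-geranyl-2-hydroxyphenyl]ethanone | COc1ccc(COc2cc(O[Si](C)(C)C(C)(C)C)c(C/C=C(\C)CCC=C(C)C)c(O)c2C(C)=O)cc1O[Si](C)(C)C(C)(C)C | intermediate
9 | 1-[2-{[3-(tert-butyldimethylsilyloxy)-4-methoxybenzyl]oxy}-4,6-bis(tert-butyldimethylsilyloxy)-5-geranylphenyl]ethanone | COc1ccc(COc2cc(O[Si](C)(C)C(C)(C)C)c(C/C=C(\C)CCC=C(C)C)c(O[Si](C)(C)C(C)(C)C)c2C(C)=O)cc1O[Si](C)(C)C(C)(C)C | intermediate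
10 | 4,4,4-trifluoro-1-[2-{[3-(tert-butyldimethylsilyloxy)-4-methoxybenzyl]oxy}-4,6-bis(tert-butyldimethylsilyloxy)-5-geranylphenyl]butane-1,3-dione | COc1ccc(COc2cc(O[Si](C)(C)C(C)(C)C)c(C/C=C(\C)CCC=C(C)C)c(O[Si](C)(C)C(C)(C)C)c2C(=O)CC(=O)C(F)(F)F)cc1O[Si](C)(C)C(C)(C)C | intermediate
11 | 2-diazo-1-[2-{[3-(tert-butyldimethylsilyloxy)-4-methoxybenzyl]oxy}-4,6-bis(tert-butyldimethylsilyloxy)-5-geranylphenyl]ethanone | COc1ccc(COc2cc(O[Si](C)(C)C(C)(C)C)c(C/C=C(\C)CCC=C(C)C)c(O[Si](C)(C)C(C)(C)C)c2C(=O)C=[N+]=[N-])cc1O[Si](C)(C)C(C)(C)C | intermediate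
12 | (2S)-5,7-bis(tert-butyldimethylsilyloxy)-2-[3-(tert-butyldimethylsilyloxy)-4-methoxyphenyl]-6-geranylchroman-4-one | COc1ccc([C@@H]2CC(=O)c3c(cc(O[Si](C)(C)C(C)(C)C)c(C/C=C(\C)CCC=C(C)C)c3O[Si](C)(C)C(C)(C)C)O2)cc1O[Si](C)(C)C(C)(C)C | intermediate
13 | (2S)-6-geranyl-5,7-dihydroxy-2-(3-hydroxy-4-methoxyphenyl)chroman-4-one | COc1ccc([C@@H]2CC(=O)c3c(cc(O)c(C/C=C(\C)CCC=C(C)C)c3O)O2)cc1O | target

**Step count**
Total: 9 steps. Longest linear sequence: 7 steps (1, 2, 5, 6, 7, 8, 9) from 2,4,6-trihydroxyacetophenone; steps 3 and 4 form a two-step branch from isovanillin.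

**Steps most likely to fail**

Step 8. The carbenoid may be captured by the lone pair of O1, followed by a [1,2]-benzyl shift, instead of inserting. The catalyst may also distinguish the two enantiotopic benzylic hydrogens poorly. The fallback sets out from 4 and returns at 12; it sets C2 by asymmetric conjugate arylation of a chromone instead.
- Mitsunobu reaction of 4 with allyl alcohol (PPh3, DIAD) should give 1-[6-(allyloxy)-4-(tert-butyldimethylsilyloxy)-3-geranyl-2-hydroxyphenyl]ethanone F1.
- Silylation with TBSOTf and 2,6-lutidine gives 1-[2-(allyloxy)-4,6-bis(tert-butyldimethylsilyloxy)-5-geranylphenyl]ethanone F2.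
- Allyl transfer to morpholine with Pd(PPh3)4 frees the O1 hydroxyl as 1-[2,4-bis(tert-butyldimethylsilyloxy)-3-geranyl-6-hydroxyphenyl]ethanone F3.
- Heating with Me2NCH(OMe)2 gives the enaminone (E)-3-(dimethylamino)-1-[2,4-bis(tert-butyldimethylsilyloxy)-3-geranyl-6-hydroxyphenyl]prop-2-en-1-one F4.
- Mild acid (AcOH, toluene, 60 °C) closes it to 5,7-bis(tert-butyldimethylsilyloxy)-6-geranylchromen-4-one F5.
- Asymmetric 1,4-addition of purchased [3-(tert-butyldimethylsilyloxy)-4-methoxyphenyl]boronic acid, catalysed by [Rh(OH)(cod)]2 with a chiral bisphosphine of the MeO-BIPHEP type (antipode chosen for 2S) in toluene/water without added base, then gives 12.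

Step 5. The etherification may take place at the geranyl-flanked hydroxyl or at both ortho hydroxyls, or the 4-O-silyl group may be lost to the basic betaine. The fallback sets out from 1 (using 7 and 2) and returns at 9; it etherifies before geranylation, on a substrate with only one free hydroxyl, so the ether site is no longer a matter of selectivity.
- Bis-silylation of 1 (TBSCl, 2 equiv, imidazole) leaves only the chelated hydroxyl and gives 1-[2,4-bis(tert-butyldimethylsilyloxy)-6-hydroxyphenyl]ethanone F6.
- Mitsunobu reaction with 7 gives 1-[2-{[3-(tert-butyldimethylsilyloxy)-4-methoxybenzyl]oxy}-4,6-bis(tert-butyldimethylsilyloxy)phenyl]ethanone F7.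
- K2CO3 in MeOH at 0 °C removes the two acyl-activated ring A silyl ethers and should leave the unactivated one, giving 1-[2-{[3-(tert-butyldimethylsilyloxy)-4-methoxybenzyl]oxy}-4,6-dihydroxyphenyl]ethanone F8.
- C-geranylation with 2 (DBU, THF) at the ring carbon between the two hydroxyls gives 1-[2-{[3-(tert-butyldimethylsilyloxy)-4-methoxybenzyl]oxy}-5-geranyl-4,6-dihydroxyphenyl]ethanone F9.
- Double silylation (TBSOTf, 2,6-lutidine) gives 9.

Step 7. A flanking silyl group may migrate from the aryl oxygen to the enolate oxygen before C-acylation, trifluoroacetylation of the hindered enolate may be incomplete, or silyl ethers may be cleaved in the amine/water medium. The fallback sets out from 9 and returns at 11; it avoids any enolate anion.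
- Heating 9 with Me2NCH(OMe)2 gives the enaminone (E)-3-(dimethylamino)-1-[2-{[3-(tert-butyldimethylsilyloxy)-4-methoxybenzyl]oxy}-4,6-bis(tert-butyldimethylsilyloxy)-5-geranylphenyl]prop-2-en-1-one F10.
- Tosyl azide in MeCN at rt adds to the enamine double bond, and the triazoline fragments to 11 and a sulfonyl formamidine.

**Further compounds**
F1 | step 8 | 1-[6-(allyloxy)-4-(tert-butyldimethylsilyloxy)-3-geranyl-2-hydroxyphenyl]ethanone | C=CCOc1cc(O[Si](C)(C)C(C)(C)C)c(C/C=C(\C)CCC=C(C)C)c(O)c1C(C)=O
F2 | step 8 | 1-[2-(allyloxy)-4,6-bis(tert-butyldimethylsilyloxy)-5-geranylphenyl]ethanone | C=CCOc1cc(O[Si](C)(C)C(C)(C)C)c(C/C=C(\C)CCC=C(C)C)c(O[Si](C)(C)C(C)(C)C)c1C(C)=O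
F3 | step 8 | 1-[2,4-bis(tert-butyldimethylsilyloxy)-3-geranyl-6-hydroxyphenyl]ethanone | CC(=O)c1c(O)cc(O[Si](C)(C)C(C)(C)C)c(C/C=C(\C)CCC=C(C)C)c1O[Si](C)(C)C(C)(C)C
F4 | step 8 | (E)-3-(dimethylamino)-1-[2,4-bis(tert-butyldimethylsilyloxy)-3-geranyl-6-hydroxyphenyl]prop-2-en-1-one | CN(C)/C=C/C(=O)c1c(O)cc(O[Si](C)(C)C(C)(C)C)c(C/C=C(\C)CCC=C(C)C)c1O[Si](C)(C)C(C)(C)C
F5 | step 8 | 5,7-bis(tert-butyldimethylsilyloxy)-6-geranylchromen-4-one | O=c1ccoc2cc(O[Si](C)(C)C(C)(C)C)c(C/C=C(\C)CCC=C(C)C)c(O[Si](C)(C)C(C)(C)C)c12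
F6 | step 5 | 1-[2,4-bis(tert-butyldimethylsilyloxy)-6-hydroxyphenyl]ethanone | CC(=O)c1c(O)cc(O[Si](C)(C)C(C)(C)C)cc1O[Si](C)(C)C(C)(C)C
F7 | step 5 | 1-[2-{[3-(tert-butyldimethylsilyloxy)-4-methoxybenzyl]oxy}-4,6-bis(tert-butyldimethylsilyloxy)phenyl]ethanone | COc1ccc(COc2cc(O[Si](C)(C)C(C)(C)C)cc(O[Si](C)(C)C(C)(C)C)c2C(C)=O)cc1O[Si](C)(C)C(C)(C)C
F8 | step 5 | 1-[2-{[3-(tert-butyldimethylsilyloxy)-4-methoxybenzyl]oxy}-4,6-dihydroxyphenyl]ethanone | COc1ccc(COc2cc(O)cc(O)c2C(C)=O)cc1O[Si](C)(C)C(C)(C)C
F9 | step 5 | 1-[2-{[3-(tert-butyldimethylsilyloxy)-4-methoxybenzyl]oxy}-5-geranyl-4,6-dihydroxyphenyl]ethanone | COc1ccc(COc2cc(O)c(C/C=C(\C)CCC=C(C)C)c(O)c2C(C)=O)cc1O[Si](C)(C)C(C)(C)C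
F10 | step 7 | (E)-3-(dimethylamino)-1-[2-{[3-(tert-butyldimethylsilyloxy)-4-methoxybenzyl]oxy}-4,6-bis(tert-butyldimethylsilyloxy)-5-geranylphenyl]prop-2-en-1-one | COc1ccc(COc2cc(O[Si](C)(C)C(C)(C)C)c(C/C=C(\C)CCC=C(C)C)c(O[Si](C)(C)C(C)(C)C)c2C(=O)/C=C/N(C)C)cc1O[Si](C)(C)C(C)(C)C
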